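**Retrosynthetic overview**

1. 26 ⇐ 25 by release of the diols; 25 ⇐ 24 by an amine/arylboronic acid oxa-Michael addition (key step, new) that forms C14–O and sets C13 and C14 through a temporary, necessarily cis-fused dioxaborinane.
2. 24 ⇐ 23 by ring-closing metathesis (lactone ring) ⇐ aldehyde 19 by a β-isocupreidine-catalysed Morita–Baylis–Hillman reaction (sets C12).
3. 19 ⇐ triol 17 ⇐ epoxy allylsilane 14: one cation–olefin cascade closes ring A, then ring B (sets C5, C9, C10; relays C3/C4; gives the exocyclic alkene).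
4. 14 ⇐ (Z)-allylic alcohol 13 by Sharpless epoxidation (first stereocentres, C3/C4) ⇐ enynol 9 by carbocupration and ethylene oxide trapping.
5. 9 ⇐ geranyl chloride 1 by ozonolysis, Still–Gennari olefination, reduction and propargylation.

Assumption: the target is taken exactly as drawn; locants C1–C20 follow labdane numbering; catalysts (L-(+)-diethyl tartrate, β-isocupreidine, the cinchona thiourea) are bought and not counted as starting materials.

**Route**

Step 1
Reactants: 1 geranyl chloride
Product: 3 (4E)-6-chloro-4-methylhex-4-enal, via ozonide 2 (not isolated)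
Conditions: O3 (1.0 equiv), CH2Cl2, −78 °C; then PPh3, −78 → 0 °C
Reagents that add atoms: ozone, O=[O+][O-]
Why: Chemoselective ozonolysis: the allylic chloride deactivates the C2=C3 alkene, so ozone cleaves only the electron-rich distal alkene and PPh3 reduces the ozonide to the aldehyde.

Step 2
Reactants: 3 (4E)-6-chloro-4-methylhex-4-enal; 4 ethyl 2-[bis(2,2,2-trifluoroethoxy)phosphoryl]propanoate
Product: 5 ethyl (2Z,6E)-8-chloro-2,6-dimethylocta-2,6-dienoate
Conditions: KN(SiMe3)2, 18-crown-6, THF, −78 °C
Reagents that add atoms: none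
Why: Still–Gennari (Z-selective Horner–Wadsworth–Emmons) olefination: the bis(trifluoroethyl) phosphonate under dissociating K/18-crown-6 conditions gives the (Z)-2-methyl enoate (typically >15:1), which places the future C19 carbon cis to the chain.

Step 3
Reactants: 5 ethyl (2Z,6E)-8-chloro-2,6-dimethylocta-2,6-dienoate
Product: 6 (2Z,6E)-8-chloro-2,6-dimethylocta-2,6-dien-1-ol
Conditions: iBu2AlH (2.3 equiv), CH2Cl2, −78 °C; aq. potassium sodium tartrate
Reagents that add atoms: none
Why: 1,2-Reduction of the enoate by iBu2AlH at −78 °C gives the allylic alcohol and leaves the allylic chloride and both alkene geometries untouched.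

Step 4
Reactants: 6 (2Z,6E)-8-chloro-2,6-dimethylocta-2,6-dien-1-ol; 7 trimethyl(prop-1-yn-1-yl)silane
Product: 9 (2Z,6E)-2,6-dimethylundeca-2,6-dien-10-yn-1-ol, via silylalkyne 8 (not isolated)
Conditions: n-BuLi (2.3 equiv), THF, −78 → 0 °C; then K2CO3 (cat.), MeOH, 23 °C
Reagents that add atoms: none
Why: SN2 alkylation of the primary allylic chloride by the propargyllithium from 7 (the C-silyl group suppresses allenyl coupling; one equivalent of n-BuLi first turns the alcohol into its alkoxide), followed by protodesilylation of the alkynylsilane.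

Step 5
Reactants: 9 (2Z,6E)-2,6-dimethylundeca-2,6-dien-10-yn-1-ol; 10 [(trimethylsilyl)methyl]magnesium chloride; 11 oxirane
Product: 13 (2Z,6E,10Z)-2,6-dimethyl-10-[(trimethylsilyl)methyl]trideca-2,6,10-triene-1,13-diol, via alkenylcopper 12 (not isolated)
Conditions: 10 (3 equiv; 1 equiv first to form the alkoxide of 9), CuBr·SMe2 (2 equiv), Et2O/Me2S, −40 → −20 °C; then 11 (excess), THF, −30 → 0 °C; aq. NH4Cl
Reagents that add atoms: none
Why: Normant carbocupration: Me3SiCH2Cu adds syn across the terminal alkyne with carbon going to the internal position, and the alkenylcopper opens ethylene oxide with retention, so CH2SiMe3 and the hydroxyethyl chain end up cis (10Z), as needed later for the exocyclic alkene and the equatorial side chain.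

Step 6
Reactants: 13 (2Z,6E,10Z)-2,6-dimethyl-10-[(trimethylsilyl)methyl]trideca-2,6,10-triene-1,13-diol
Product: 14 {(2S,3R)-3-[(3E,7Z)-10-hydroxy-3-methyl-7-[(trimethylsilyl)methyl]deca-3,7-dien-1-yl]-2-methyloxiran-2-yl}methanol
Conditions: Ti(OiPr)4 (10 mol%), L-(+)-diethyl tartrate (12 mol%), t-BuOOH (2 equiv), 4 Å MS, CH2Cl2, −20 °C
Reagents that add atoms: tert-butyl hydroperoxide, CC(C)(C)OO
Why: Sharpless asymmetric epoxidation: the Ti/tartrate catalyst binds the allylic alcohol and oxidises only that alkene (allylsilane and remote alkene untouched), L-(+)-diethyl tartrate giving the (2S,3R)-epoxide in about 90% ee, which sets the first two stereocentres (future C4 and C3).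

Step 7
Reactants: 14 {(2S,3R)-3-[(3E,7Z)-10-hydroxy-3-methyl-7-[(trimethylsilyl)methyl]deca-3,7-dien-1-yl]-2-methyloxiran-2-yl}methanol
Product: 17 (1R,2R,4aS,5R,8aS)-5-(2-hydroxyethyl)-1-(hydroxymethyl)-1,4a-dimethyl-6-methylidenedecahydronaphthalen-2-ol, via bis-silyl ether 15 (not isolated), via cyclised bis-silyl ether 16 (not isolated)
Conditions: (Me3Si)2NH, Me3SiCl (cat.), CH2Cl2, 23 °C, then evaporation; MeAlCl2 (2.2 equiv), CH2Cl2, −78 °C; then 1 M HCl, THF, 0 °C
Reagents that add atoms: none
Why: Epoxide-initiated cation–olefin bicyclisation of an allylsilane-terminated polyene (after transient O-silylation): the Lewis-acid-activated epoxide is opened at the fully substituted carbon with inversion by the (E)-alkene through a chair–chair transition state, so C3–O is equatorial, the CH2O group that was cis to the chain is axial at C4, the ring fusion is trans, and the (Z)-allylsilane terminates at C9 with loss of silicon to give the equatorial side chain and the C8 exocyclic methylidene, the acid work-up removing the silyl ethers.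

Step 8
Reactants: 17 (1R,2R,4aS,5R,8aS)-5-(2-hydroxyethyl)-1-(hydroxymethyl)-1,4a-dimethyl-6-methylidenedecahydronaphthalen-2-ol
Product: 18 3,19-O-isopropylidene acetal of triol 17
Conditions: Me2C(OMe)2, PPTS (cat.), CH2Cl2, 23 °C
Reagents that add atoms: 2,2-dimethoxypropane, COC(C)(C)OC
Why: Acetalisation under thermodynamic control: only the 1,3-related 3-OH/C19-OH pair can close a six-membered isopropylidene acetal, which leaves the primary C12 alcohol free.

Step 9
Reactants: 18 3,19-O-isopropylidene acetal of triol 17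
Product: 19 3,19-O-isopropylidene C12 aldehyde
Conditions: TEMPO (10 mol%), PhI(OAc)2 (1.2 equiv), CH2Cl2, 23 °C
Reagents that add atoms: none
Why: TEMPO/PhI(OAc)2 oxidation (oxoammonium catalysis) stops at the aldehyde under near-neutral conditions, and no stereocentre is α to the new carbonyl.

Step 10
Reactants: 19 3,19-O-isopropylidene C12 aldehyde; 20 1,1,1,3,3,3-hexafluoropropan-2-yl prop-2-enoate; 21 prop-2-en-1-ol
Product: 23 allyl (3R)-3-hydroxy-2-methylidenebutanoate carrying the decalin of 19 at C4, via hexafluoroisopropyl ester 22 (not isolated)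
Conditions: β-isocupreidine (10 mol%), DMF, −55 °C, 72 h; then 21 (10 equiv), Et3N, 0 → 23 °C
Reagents that add atoms: none
Why: Morita–Baylis–Hillman reaction catalysed by β-isocupreidine: the quinuclidine nitrogen adds to the acrylate and the C6′ phenol organises the aldol step so that the (R)-carbinol (C12) forms under catalyst control (high ee is typical for unbranched aliphatic aldehydes), after which the activated hexafluoroisopropyl ester is transesterified by allyl alcohol.

Step 11
Reactants: 23 allyl (3R)-3-hydroxy-2-methylidenebutanoate carrying the decalin of 19 at C4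
Product: 24 3-[(1R)-1-hydroxy-2-(decalinyl)ethyl]furan-2(5H)-one
Conditions: second-generation Grubbs catalyst (H2IMes)(PCy3)Cl2Ru=CHPh (5 mol%), toluene (5 mM), 80 °C
Reagents that add atoms: none
Why: Ring-closing metathesis of the allyl 2-substituted acrylate closes the α-substituted butenolide with loss of ethene, the hindered 1,1-disubstituted C8 methylidene not taking part.

Step 12
Reactants: 24 3-[(1R)-1-hydroxy-2-(decalinyl)ethyl]furan-2(5H)-one
Product: 25 cyclic phenylboronate of the 12,14-diol (2-phenyl-1,3,2-dioxaborinane cis-fused to the γ-lactone; 12R,13R,14S; 3,19-acetonide retained)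
Conditions: PhB(OH)2 (1.3 equiv), quinidine-derived 3,5-bis(trifluoromethyl)phenyl thiourea (10 mol%), 4 Å MS, toluene, 23 → 40 °C
Reagents that add atoms: phenylboronic acid, OB(O)c1ccccc1
Why: Proposed new method: phenylboronic acid condenses with the only free hydroxyl (C12) to a boronic hemiester whose B–OH oxygen, made nucleophilic by the quinuclidine base while the thiourea hydrogen-bonds the lactone carbonyl, adds intramolecularly to C14 of the butenolide (6-endo-trig oxa-Michael addition), and the enolate is protonated at C13 on the opposite face because the new dioxaborinane can only be cis-fused to the five-membered lactone, which forces the C12 branch and O14 cis (13R,14S); the face is chosen by the (12R) centre, since allylic 1,3-strain keeps H12 rather than C11 in the butenolide plane next to the carbonyl; the closest known reaction type is the amine-catalysed boronic-acid-hemiester oxa-Michael addition of γ- and δ-hydroxy enones (exo mode), which has not been shown in this endo mode on an α-(1-hydroxyalkyl)butenolide.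

Step 13
Reactants: 25 cyclic phenylboronate of the 12,14-diol
Product: 26 (3R,4S)-4-hydroxy-3-[(1R)-1-hydroxy-2-[(1R,4aS,5R,6R,8aS)-6-hydroxy-5-(hydroxymethyl)-5,8a-dimethyl-2-methylidenedecahydronaphthalen-1-yl]ethyl]oxolan-2-one (CNP0113086.1)
Conditions: pinacol (3 equiv), AcOH/THF/H2O (3:1:1), 23 °C
Reagents that add atoms: none
Why: Boronate transesterification to pinacol and acid-catalysed acetal hydrolysis free the four hydroxyl groups under mildly acidic conditions that neither epimerise C13 nor eliminate the C14 hydroxyl.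

**Compound list**

1 | geranyl chloride, (2E)-1-chloro-3,7-dimethylocta-2,6-diene | CC(C)=CCC/C(C)=C/CCl | starting material
2 | ozonide, 3-[(3E)-5-chloro-3-methylpent-3-en-1-yl]-5,5-dimethyl-1,2,4-trioxolane | CC1(C)OOC(CC/C(C)=C/CCl)O1 | intermediate
3 | (4E)-6-chloro-4-methylhex-4-enal | O=CCC/C(C)=C/CCl | intermediate
4 | ethyl 2-[bis(2,2,2-trifluoroethoxy)phosphoryl]propanoate | CCOC(=O)C(C)P(=O)(OCC(F)(F)F)OCC(F)(F)F | starting material
5 | ethyl (2Z,6E)-8-chloro-2,6-dimethylocta-2,6-dienoate | CCOC(=O)/C(C)=C\CC/C(C)=C/CCl | intermediate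
6 | (2Z,6E)-8-chloro-2,6-dimethylocta-2,6-dien-1-ol | OC/C(C)=C\CC/C(C)=C/CCl | intermediate
7 | trimethyl(prop-1-yn-1-yl)silane | CC#C[Si](C)(C)C | starting material
8 | (2Z,6E)-2,6-dimethyl-11-(trimethylsilyl)undeca-2,6-dien-10-yn-1-ol | OC/C(C)=C\CC/C(C)=C/CCC#C[Si](C)(C)C | intermediate
9 | (2Z,6E)-2,6-dimethylundeca-2,6-dien-10-yn-1-ol | OC/C(C)=C\CC/C(C)=C/CCC#C | intermediate
10 | [(trimethylsilyl)methyl]magnesium chloride | C[Si](C)(C)C[Mg]Cl | starting material
11 | oxirane (ethylene oxide) | C1CO1 | starting material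
12 | alkenylcopper: chloromagnesium (2Z,6E,10Z)-11-cuprio-2,6-dimethyl-10-[(trimethylsilyl)methyl]undeca-2,6,10-trien-1-olate | Cl[Mg]OC/C(C)=C\CC/C(C)=C/CC/C(C[Si](C)(C)C)=C/[Cu] | intermediate
13 | (2Z,6E,10Z)-2,6-dimethyl-10-[(trimethylsilyl)methyl]trideca-2,6,10-triene-1,13-diol | OC/C(C)=C\CC/C(C)=C/CC/C(C[Si](C)(C)C)=C/CCO | intermediate
14 | {(2S,3R)-3-[(3E,7Z)-10-hydroxy-3-methyl-7-[(trimethylsilyl)methyl]deca-3,7-dien-1-yl]-2-methyloxiran-2-yl}methanol | OC[C@]1(C)O[C@@H]1CC/C(C)=C/CC/C(C[Si](C)(C)C)=C/CCO | intermediate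
15 | bis(trimethylsilyl) ether of 14 | C[Si](C)(C)OC[C@]1(C)O[C@@H]1CC/C(C)=C/CC/C(C[Si](C)(C)C)=C/CCO[Si](C)(C)C | intermediate
16 | cyclised bis-silyl ether: 12,19-bis(trimethylsilyl) ether of 17 (3-OH free; 3R,4R,5S,9R,10S) | C=C1CC[C@@H]2[C@](C)(CO[Si](C)(C)C)[C@H](O)CC[C@@]2(C)[C@@H]1CCO[Si](C)(C)C | intermediate
17 | (1R,2R,4aS,5R,8aS)-5-(2-hydroxyethyl)-1-(hydroxymethyl)-1,4a-dimethyl-6-methylidenedecahydronaphthalen-2-ol (labdane locants 3R,4R,5S,9R,10S; 3-OH equatorial, C19 CH2OH axial, trans-decalin) | C=C1CC[C@@H]2[C@](C)(CO)[C@H](O)CC[C@@]2(C)[C@@H]1CCO | intermediate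
18 | 3,19-O-isopropylidene acetal of 17 (six-membered acetonide across O3 and O19; C12 alcohol free) | C=C1CC[C@@H]2[C@]3(C)COC(C)(C)O[C@@H]3CC[C@@]2(C)[C@@H]1CCO | intermediate
19 | 3,19-O-isopropylidene C12 aldehyde (CH2CHO on C9) | C=C1CC[C@@H]2[C@]3(C)COC(C)(C)O[C@@H]3CC[C@@]2(C)[C@@H]1CC=O | intermediate
20 | 1,1,1,3,3,3-hexafluoropropan-2-yl prop-2-enoate | C=CC(=O)OC(C(F)(F)F)C(F)(F)F | starting material
21 | prop-2-en-1-ol (allyl alcohol) | C=CCO | starting material
22 | 1,1,1,3,3,3-hexafluoropropan-2-yl (3R)-3-hydroxy-2-methylidenebutanoate carrying the decalin of 19 at C4 | C=C1CC[C@@H]2[C@]3(C)COC(C)(C)O[C@@H]3CC[C@@]2(C)[C@@H]1C[C@@H](O)C(=C)C(=O)OC(C(F)(F)F)C(F)(F)F | intermediate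
23 | allyl (3R)-3-hydroxy-2-methylidenebutanoate carrying the decalin of 19 at C4 | C=C1CC[C@@H]2[C@]3(C)COC(C)(C)O[C@@H]3CC[C@@]2(C)[C@@H]1C[C@@H](O)C(=C)C(=O)OCC=C | intermediate
24 | 3-[(1R)-1-hydroxy-2-(decalinyl)ethyl]furan-2(5H)-one | C=C1CC[C@@H]2[C@]3(C)COC(C)(C)O[C@@H]3CC[C@@]2(C)[C@@H]1C[C@@H](O)C1=CCOC1=O | intermediate
25 | cyclic phenylboronate: 2-phenyl-1,3,2-dioxaborinane across O12 and O14, cis-fused to the γ-lactone (12R,13R,14S); 3,19-acetonide | C=C1CC[C@@H]2[C@]3(C)COC(C)(C)O[C@@H]3CC[C@@]2(C)[C@@H]1C[C@H]1OB(c2ccccc2)O[C@@H]2COC(=O)[C@H]12 | intermediate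
26 | (3R,4S)-4-hydroxy-3-[(1R)-1-hydroxy-2-[(1R,4aS,5R,6R,8aS)-6-hydroxy-5-(hydroxymethyl)-5,8a-dimethyl-2-methylidenedecahydronaphthalen-1-yl]ethyl]oxolan-2-one | C=C1CC[C@@H]2[C@](C)(CO)[C@H](O)CC[C@@]2(C)[C@@H]1C[C@@H](O)[C@H]1C(=O)OC[C@H]1O | target

**Count and risks**

Total step count: 13. Longest linear sequence: 13 steps (1 → 26).

The three steps most likely to fail, each with its fallback:

First, step 5. The silylmethylcopper may add sluggishly to this polyfunctional enynol, or the alkenylcopper may fail to open ethylene oxide. The fallback reverses the order of bond formation, putting the two-carbon unit on first and the silylmethyl group last. It sets out from 9: double deprotonation (n-BuLi) and BF3·OEt2-assisted opening of 11 by the acetylide give (2Z,6E)-2,6-dimethyltrideca-2,6-dien-10-yne-1,13-diol F1. AuCl-catalysed 5-endo hydroalkoxylation of the homopropargylic alcohol gives 5-[(3E,7Z)-9-hydroxy-4,8-dimethylnona-3,7-dien-1-yl]-2,3-dihydrofuran F2. Nickel-catalysed ring-opening coupling of this cyclic enol ether with 10 (NiCl2(PPh3)2, benzene, reflux) replaces the ring C–O bond by C–CH2SiMe3 with retention of geometry and comes back to the route at 13.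

Second, step 10. The hindered, β-branched aldehyde may react slowly at −55 °C, and the dioxanone side product or the one-pot transesterification may erode the yield. The fallback replaces the organocatalytic acrylate coupling and the metathesis by a stoichiometric aldol/elimination. It sets out from 19: aldol addition of the lithium enolate of racemic 3-(phenylselanyl)oxolan-2-one (from γ-butyrolactone; LiN(iPr)2, THF, −78 °C) gives the selenide aldol 3-[1-hydroxy-2-(decalinyl)ethyl]-3-(phenylselanyl)oxolan-2-one F3. H2O2/pyridine at 0 °C then causes selenoxide syn-elimination into the ring. This comes back to the route at 24, bypassing 23 and step 11. The weakness is that C12 is not controlled: the C12 epimer is removed by chromatography and recycled by Mitsunobu inversion.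

Third, step 12, the proposed new step. The 6-endo addition may be slow, the amine may instead deprotonate the butenolide at C15, or the face selectivity may be lower than the strain argument predicts. The fallback uses known chemistry, copper-catalysed conjugate borylation followed by oxidation. It sets out from 24: B2pin2, CuCl (5 mol%), a chiral Josiphos-type bisphosphine, NaOtBu and MeOH in THF give the β-boryl lactone F4. The ligand is chosen to deliver boron to the C14 face that becomes 14S, and protonation of the enolate anti to boron should give the 13,14-cis isomer, though this is the uncertain point. NaBO3·4H2O oxidises the C–B bond with retention to the 12,14-diol 3,19-acetonide F5. AcOH/H2O then removes the acetonide, and the sequence comes back to the route at 26.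

Further compounds
F1 | step 5 | (2Z,6E)-2,6-dimethyltrideca-2,6-dien-10-yne-1,13-diol | OC/C(C)=C\CC/C(C)=C/CCC#CCCO
F2 | step 5 | 5-[(3E,7Z)-9-hydroxy-4,8-dimethylnona-3,7-dien-1-yl]-2,3-dihydrofuran | OC/C(C)=C\CC/C(C)=C/CCC1=CCCO1
F3 | step 10 | 3-[1-hydroxy-2-(decalinyl)ethyl]-3-(phenylselanyl)oxolan-2-one (3,19-acetonide; mixture at C12 and C13) | C=C1CC[C@@H]2[C@]3(C)COC(C)(C)O[C@@H]3CC[C@@]2(C)[C@@H]1CC(O)C1([Se]c2ccccc2)CCOC1=O
F4 | step 12 | (12R,13S,14S)-14-(4,4,5,5-tetramethyl-1,3,2-dioxaborolan-2-yl) lactone: 24 after conjugate borylation and protonation (3,19-acetonide) | C=C1CC[C@@H]2[C@]3(C)COC(C)(C)O[C@@H]3CC[C@@]2(C)[C@@H]1C[C@@H](O)[C@H]1C(=O)OC[C@H]1B1OC(C)(C)C(C)(C)O1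
F5 | step 12 | 3,19-O-isopropylidene derivative of 26 | C=C1CC[C@@H]2[C@]3(C)COC(C)(C)O[C@@H]3CC[C@@]2(C)[C@@H]1C[C@@H](O)[C@H]1C(=O)OC[C@H]1O
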